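Locants: ring A = C1(Br), C2, C3, C4(Me, OH), C4a(OH), C8a(Me); ring B = C4a, C5=C6, C7(=O), C8, C8a; ring C = C1′(Me, bonded to C6), C2′(Me2), C3′(Br), C4′, C5′. The enabling feature is the ring-fusion oxygen on C4a trans to the C8a methyl with C5=C6 beside it: the retron of a 1-silyloxy diene (C7=C6–C5=C4a) adding to an isopropenyl ketone (C8=C8a–C1=O).
Cuts: both O–Si bonds, the C7 carbonyl (allylic oxidation) and C1–H (bromoalkene, from a C1 ketone); then C4a–C8a and C7–C8 together (intramolecular Diels–Alder), which opens rings A and B; then C1–C8a (Weinreb amide plus isopropenyl Grignard), the dienol O–Si bond, C4a–C5 (alkenylalane plus aldehyde) and C6–C7 (carboalumination methyl).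
Forward: ring C is built first as a bromoalkyne from camphanic acid (steps 1–6) and the C1–C4a chain from (R)-linalool (steps 7–10). They are joined at C5–C4a (step 11), the enone becomes the silyloxy diene, the dienophile is unveiled last (step 14), and rings A and B close in one operation (step 15). Steps 16–20 adjust C1 and C7 and remove silicon.
Stereochemistry: C1′ from camphanic acid; C3′ from a reagent-controlled CBS reduction followed by Appel inversion; C4 from (R)-linalool; C4a and C8a from the cycloaddition (tether exo, diene face dictated by C4); C1 from face-selective hydrogenation of the bromoalkene.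

Key step: step 15

Remark: (1R,4S)-camphanic acid, (R)-linalool and CH2=C(CH3)MgBr are taken as commercial; carbinol centres that are oxidised in the following step (C1 of 4, C5 of 17) are carried as epimer mixtures.

Step 1
Reactants: 1 (1R,4S)-4,7,7-trimethyl-3-oxo-2-oxabicyclo[2.2.1]heptane-1-carboxylic acid [(+)-camphanic acid]
Product: 3 (1S)-1,2,2-trimethyl-3-oxocyclopentane-1-carboxylic acid, via disodium hydroxycamphorate 2 (not isolated)
Conditions: NaOH (2.2 equiv), H2O, 80 °C; then NaOCl (aq), HCl to pH 6, 0 °C → rt; HCl to pH 2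
Reagents that add atoms: sodium hydroxide, [Na+].[OH-]
Why: Saponification opens the γ-lactone to the tertiary α-hydroxy carboxylate 2, which hypochlorite should cleave by oxidative decarboxylation (O-chlorination, then loss of CO2 and chloride) to the ketone; the quaternary C1 stereocentre has no hydrogen and is carried through unchanged.

Step 2
Reactants: 3 (1S)-1,2,2-trimethyl-3-oxocyclopentane-1-carboxylic acid
Product: 4 (3S)-3-(hydroxymethyl)-2,2,3-trimethylcyclopentan-1-ol (both C1 epimers)
Conditions: LiAlH4, THF, 0 °C → reflux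
Reagents that add atoms: none
Why: LiAlH4 reduces both the hindered carboxylic acid and the ketone; the carbinol centre formed is not controlled and need not be, since step 3 removes it.

Step 3
Reactants: 4 (3S)-3-(hydroxymethyl)-2,2,3-trimethylcyclopentan-1-ol
Product: 5 (1S)-1,2,2-trimethyl-3-oxocyclopentane-1-carbaldehyde
Conditions: Dess–Martin periodinane (2.5 equiv), NaHCO3, CH2Cl2, 0 °C → rt
Reagents that add atoms: none
Why: Dess–Martin oxidation takes the primary alcohol to the aldehyde and the secondary alcohol back to the ketone; the α-quaternary aldehyde cannot enolise.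

Step 4
Reactants: 5 (1S)-1,2,2-trimethyl-3-oxocyclopentane-1-carbaldehyde
Product: 6 (3R)-3-ethynyl-2,2,3-trimethylcyclopentan-1-one
Conditions: dimethyl (1-diazo-2-oxopropyl)phosphonate, K2CO3, MeOH, 0 °C → rt
Reagents that add atoms: dimethyl (1-diazo-2-oxopropyl)phosphonate, COP(=O)(OC)C(=[N+]=[N-])C(C)=O
Why: Ohira–Bestmann (Seyferth–Gilbert) homologation converts the aldehyde into the terminal alkyne under K2CO3/MeOH, the neopentyl ketone being far less reactive toward the phosphonate anion.

Step 5
Reactants: 6 (3R)-3-ethynyl-2,2,3-trimethylcyclopentan-1-one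
Product: 7 (1S,3R)-3-ethynyl-2,2,3-trimethylcyclopentan-1-ol (OH cis to the C3 methyl)
Conditions: (R)-2-methyl-CBS-oxazaborolidine (0.2 equiv), catecholborane, toluene, –78 → –40 °C
Reagents that add atoms: none
Why: Corey–Bakshi–Shibata reduction under reagent control: the quaternary C2 is the large and C5H2 the small flank of the ketone, so the (R)-oxazaborolidine should deliver hydride to give the (1S)-alcohol with OH cis to the C3 methyl and trans to the ethynyl group, and catecholborane at –78 °C leaves the alkyne alone.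

Step 6
Reactants: 7 (1S,3R)-3-ethynyl-2,2,3-trimethylcyclopentan-1-ol
Product: 8 (1R,3R)-3-bromo-1-ethynyl-1,2,2-trimethylcyclopentane (Br cis to ethynyl)
Conditions: CBr4, PPh3, toluene, 0 → 60 °C
Reagents that add atoms: tetrabromomethane, BrC(Br)(Br)Br
Why: Appel reaction: bromide displaces the phosphonium-activated oxygen with inversion, a substitution known at cyclopentyl carbinols that adjoin a quaternary carbon (Mitsunobu-type inversion at C17 of steroids), which places bromine cis to the ethynyl group (3R); the neutral, non-ionising medium disfavours methyl migration, and the ethynyl group cannot participate.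

Step 7
Reactants: 9 (R)-linalool [(3R)-3,7-dimethylocta-1,6-dien-3-ol]
Product: 10 triethyl{[(3R)-3,7-dimethylocta-1,6-dien-3-yl]oxy}silane
Conditions: Et3SiOTf, 2,6-lutidine, CH2Cl2, –78 → 0 °C
Reagents that add atoms: triethylsilyl trifluoromethanesulfonate, CC[Si](CC)(CC)OS(=O)(=O)C(F)(F)F
Why: Silyl triflate with a hindered pyridine base silylates the tertiary allylic alcohol without touching the stereocentre.

Step 8
Reactants: 10 triethyl{[(3R)-3,7-dimethylocta-1,6-dien-3-yl]oxy}silane
Product: 11 methyl (4R)-4-methyl-4-[(triethylsilyl)oxy]hex-5-enoate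
Conditions: O3 (1.0 equiv), NaOH, MeOH–CH2Cl2, –78 °C
Reagents that add atoms: ozone, [O-][O+]=O; methanol, CO
Why: Ozonolysis in methanolic NaOH turns an alkene carbon directly into a methyl ester (the carbonyl oxide is trapped by methanol and the methoxy hydroperoxide dehydrated by base), and one equivalent of ozone should select the electron-rich trisubstituted alkene over the vinyl group next to the silyloxy carbon.

Step 9
Reactants: 11 methyl (4R)-4-methyl-4-[(triethylsilyl)oxy]hex-5-enoate
Product: 12 (4R)-N-methoxy-N,4-dimethyl-4-[(triethylsilyl)oxy]hex-5-enamide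
Conditions: MeNH(OMe)·HCl, i-PrMgCl, THF, –20 → 0 °C
Reagents that add atoms: N,O-dimethylhydroxylamine hydrochloride, CNOC.Cl
Why: Aminolysis of the ester by the chloromagnesium amide of N,O-dimethylhydroxylamine gives the Weinreb amide, a carbonyl group that later accepts exactly one organometallic equivalent.

Step 10
Reactants: 12 (4R)-N-methoxy-N,4-dimethyl-4-[(triethylsilyl)oxy]hex-5-enamide
Product: 14 (4R)-N-methoxy-N,4-dimethyl-5-oxo-4-[(triethylsilyl)oxy]pentanamide, via ozonide 13 (not isolated)
Conditions: O3, CH2Cl2, –78 °C; then Me2S, –78 °C → rt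
Reagents that add atoms: ozone, [O-][O+]=O
Why: Ozonolysis with reductive work-up cleaves the remaining vinyl group to the aldehyde, which has no α-hydrogen and therefore cannot epimerise at C4.

Step 11
Reactants: 8 (1R,3R)-3-bromo-1-ethynyl-1,2,2-trimethylcyclopentane; 14 (4R)-N-methoxy-N,4-dimethyl-5-oxo-4-[(triethylsilyl)oxy]pentanamide
Product: 17 (4R,6E)-7-[(1R,3R)-3-bromo-1,2,2-trimethylcyclopentyl]-5-hydroxy-N-methoxy-N,4-dimethyl-4-[(triethylsilyl)oxy]oct-6-enamide (both C5 epimers), via alkenyldimethylalane 15 (not isolated), via lithium alkenyltrimethylaluminate 16 (not isolated)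
Conditions: Me3Al, Cp2ZrCl2 (0.25 equiv), ClCH2CH2Cl, 23 °C; volatiles removed in vacuo; MeLi, THF, –78 °C; then 14, –78 → 0 °C
Reagents that add atoms: trimethylaluminium, C[Al](C)C
Why: Negishi carboalumination adds methyl and aluminium syn across the alkyne with aluminium on the terminal carbon (this methyl becomes C7), and the ate complex formed with MeLi should transfer its alkenyl group to the aldehyde much faster than to the Weinreb amide; the carbinol centre is formed without control and is oxidised in step 12.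

Step 12
Reactants: 17 allylic alcohol (C4a carbinol, plan locants)
Product: 18 (4R,6E)-7-[(1R,3R)-3-bromo-1,2,2-trimethylcyclopentyl]-N-methoxy-N,4-dimethyl-5-oxo-4-[(triethylsilyl)oxy]oct-6-enamide
Conditions: Dess–Martin periodinane, NaHCO3, CH2Cl2, 0 °C → rt
Reagents that add atoms: none
Why: Dess–Martin oxidation of the allylic alcohol to the β,β-disubstituted enone.

Step 13
Reactants: 18 enone (C4a ketone, C5=C6, C7 methyl)
Product: 19 (4R,5Z)-7-[(1R,3R)-3-bromo-1,2,2-trimethylcyclopentyl]-N-methoxy-N,4-dimethyl-4,5-bis[(triethylsilyl)oxy]octa-5,7-dienamide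
Conditions: Et3SiOTf, Et3N, CH2Cl2, –78 → 0 °C
Reagents that add atoms: triethylsilyl trifluoromethanesulfonate, CC[Si](CC)(CC)OS(=O)(=O)C(F)(F)F
Why: Soft enolisation (silyl triflate, tertiary amine) can only give the extended dienol ether, because C4 is quaternary (no α′-hydrogen) and C1′ is quaternary (the C7 methyl holds the only γ-hydrogens); the s-cis enone places oxygen cis to C6, which fixes the (5Z) geometry, and the amide is not enolised under these conditions.

Step 14
Reactants: 19 silyl dienol ether with Weinreb amide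
Product: 21 (6R,7Z)-9-[(1R,3R)-3-bromo-1,2,2-trimethylcyclopentyl]-2,6-dimethyl-6,7-bis[(triethylsilyl)oxy]deca-1,7,9-trien-3-one, via magnesium hemiaminal 20 (not isolated)
Conditions: CH2=C(CH3)MgBr, THF, –20 → 0 °C; pH 7 phosphate buffer
Reagents that add atoms: isopropenylmagnesium bromide, CC(=C)[Mg]Br
Why: Weinreb ketone synthesis: the magnesium-chelated adduct 20 survives until work-up, so the isopropenyl ketone is formed without over-addition, and a triethylsilyl dienol ether is stable to a Grignard reagent at or below 0 °C.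

Step 15
Reactants: 21 (6R,7Z)-9-[(1R,3R)-3-bromo-1,2,2-trimethylcyclopentyl]-2,6-dimethyl-6,7-bis[(triethylsilyl)oxy]deca-1,7,9-trien-3-one
Product: 22 (4R,4aR,8aS)-6-[(1R,3R)-3-bromo-1,2,2-trimethylcyclopentyl]-4,8a-dimethyl-4,4a-bis[(triethylsilyl)oxy]-3,4,4a,7,8,8a-hexahydronaphthalen-1(2H)-one
Conditions: toluene (0.01 M), 2,6-di-tert-butyl-4-methylphenol (0.1 equiv), 150 °C, sealed tube
Reagents that add atoms: none
Why: On heating, the electron-rich (Z)-1-silyloxy diene C7=C6–C5=C4a and the isopropenyl ketone C8=C8a–C1=O should combine in a concerted, asynchronous [4+2] cycloaddition in which the C7–C8 bond (largest HOMO coefficient at C7, largest LUMO coefficient at C8) forms ahead of the C4a–C8a bond; the closest known reaction type is the thermal intramolecular Diels–Alder reaction of 1,7,9-decatrien-3-ones that carry oxygenated dienes. Ring B is closed by the cycloaddition itself (4π + 2π, suprafacial on both partners), and ring A is closed at the same time as the tether ring of a fused adduct, the four-carbon chain C1–C4 linking diene terminus C4a to dienophile carbon C8a in a chair-like array with C4a–C8a as the closing bond. C8a is set relative to C4a by the orientation of the dienophile: with the tether carbonyl exo and the C8a methyl endo, the methyl ends anti to the C4a oxygen (trans ring fusion), which is the arrangement expected for an α-methyl enone and avoids the gauche contact between an exo methyl and the inside OSiEt3 group that burdens the endo-carbonyl alternative. The absolute sense at C4a is set by C4: in the chair-like tether one C4 substituent must lie pseudo-axial on the dienophile side, 1,3 to the endo methyl, and the oxygen of the OSiEt3 group should take this site in preference to the C4 methyl, so the dienophile adds to the diene face that gives (4aR,8aS). The step therefore needs exo and facial selectivity, secured by the α-methyl group, the inside silyloxy group and the C4 stereocentre, whereas the regiochemistry is fixed by the tether and agrees with the electronic preference. The s-cis diene conformer is favoured because the bulky ring C on C6 destabilises the s-trans form, and an inside oxygen substituent is tolerated far better than an inside carbon.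

Step 16
Reactants: 22 decalin adduct (C1 ketone)
Product: 24 (4R,4aR,8aS)-6-[(1R,3R)-3-bromo-1,2,2-trimethylcyclopentyl]-4,8a-dimethyl-4,4a-bis[(triethylsilyl)oxy]-3,4,4a,7,8,8a-hexahydronaphthalen-1-yl trifluoromethanesulfonate, via potassium enolate 23 (not isolated)
Conditions: KN(SiMe3)2, THF, –78 °C; then PhNTf2, –78 → 0 °C
Reagents that add atoms: N-phenylbis(trifluoromethanesulfonimide), O=S(=O)(N(c1ccccc1)S(=O)(=O)C(F)(F)F)C(F)(F)F
Why: C2 is the only enolisable position of the ketone (C8a is quaternary), so the potassium enolate 23 forms regioselectively and is O-sulfonylated by PhNTf2 to the enol triflate, while the silyl group on the C4a oxygen rules out retro-aldol cleavage.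

Step 17
Reactants: 24 C1 enol triflate
Product: 25 (4R,4aR,8aS)-1-bromo-6-[(1R,3R)-3-bromo-1,2,2-trimethylcyclopentyl]-4,8a-dimethyl-4,4a-bis[(triethylsilyl)oxy]-3,4,4a,7,8,8a-hexahydronaphthalene (plan locants; C1=C2 and C5=C6)
Conditions: Ni(cod)2 (10 mol %), LiBr, DMA–THF (1:3), 23 °C
Reagents that add atoms: lithium bromide, [Li+].[Br-]
Why: Nickel-catalysed halide exchange of an enol triflate (oxidative addition to zerovalent nickel, triflate-for-bromide exchange, reductive elimination) should give the alkenyl bromide; the hindered secondary alkyl bromide of ring C is expected to be inert.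

Step 18
Reactants: 25 C1 bromoalkene
Product: 26 (1S,4R,4aR,8aS)-1-bromo-6-[(1R,3R)-3-bromo-1,2,2-trimethylcyclopentyl]-4,8a-dimethyl-4,4a-bis[(triethylsilyl)oxy]-1,2,3,4,4a,7,8,8a-octahydronaphthalene (plan locants)
Conditions: H2 (50 bar), [Ir(cod)(PCy3)(py)][B(3,5-(CF3)2C6H3)4] (5 mol %), CH2Cl2, 23 °C
Reagents that add atoms: none
Why: Homogeneous hydrogenation with the cationic iridium complex adds H2 cis to the trisubstituted bromoalkene without hydrogenolysis, a known way to a secondary bromide beside a quaternary carbon; the axial C8a methyl next to C1 and the axial C4 silyloxy group over C2 shield one face, so hydrogen should enter from the face of the C4a oxygen and leave bromine equatorial and cis to the C8a methyl (1S), while C5=C6, flanked by two quaternary carbons, stays intact.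

Step 19
Reactants: 26 dibromide (C7 methylene)
Product: 27 (4aR,5R,8S,8aS)-8-bromo-3-[(1R,3R)-3-bromo-1,2,2-trimethylcyclopentyl]-5,8a-dimethyl-4a,5-bis[(triethylsilyl)oxy]-4a,5,6,7,8,8a-hexahydronaphthalen-2(1H)-one
Conditions: CrO3, 3,5-dimethylpyrazole, CH2Cl2, –20 °C
Reagents that add atoms: chromium trioxide, O=[Cr](=O)=O
Why: Allylic oxidation with the CrO3–3,5-dimethylpyrazole complex converts the only allylic CH2 group (C7) into the enone carbonyl; C4a and C1′ carry no hydrogen.

Step 20
Reactants: 27 bis(triethylsilyl) ether of the target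
Product: 28 (4aR,5R,8S,8aS)-8-bromo-3-[(1R,3R)-3-bromo-1,2,2-trimethylcyclopentyl]-4a,5-dihydroxy-5,8a-dimethyl-4a,5,6,7,8,8a-hexahydronaphthalen-2(1H)-one (CNP0216929.1)
Conditions: HF·pyridine, pyridine, THF, 0 °C → rt
Reagents that add atoms: none
Why: Buffered HF·pyridine cleaves both tertiary triethylsilyl ethers; a basic fluoride source is avoided because an alkoxide at C4 could open the C4–C4a bond by vinylogous retro-aldol reaction.

Compound list
1 | (1R,4S)-4,7,7-trimethyl-3-oxo-2-oxabicyclo[2.2.1]heptane-1-carboxylic acid, (+)-camphanic acid | CC1(C)[C@](C(=O)O)(O2)CC[C@]1(C)C2=O | starting material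
2 | disodium (1S,3R)-3-hydroxy-1,2,2-trimethylcyclopentane-1,3-dicarboxylate | CC1(C)[C@@](O)(C(=O)[O-])CC[C@]1(C)C(=O)[O-].[Na+].[Na+] | intermediate (not isolated)
3 | (1S)-1,2,2-trimethyl-3-oxocyclopentane-1-carboxylic acid | CC1(C)C(=O)CC[C@]1(C)C(=O)O | intermediate
4 | (3S)-3-(hydroxymethyl)-2,2,3-trimethylcyclopentan-1-ol, C1 epimers | CC1(C)C(O)CC[C@]1(C)CO | intermediate
5 | (1S)-1,2,2-trimethyl-3-oxocyclopentane-1-carbaldehyde | CC1(C)C(=O)CC[C@]1(C)C=O | intermediate
6 | (3R)-3-ethynyl-2,2,3-trimethylcyclopentan-1-one | CC1(C)C(=O)CC[C@]1(C)C#C | intermediate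
7 | (1S,3R)-3-ethynyl-2,2,3-trimethylcyclopentan-1-ol | CC1(C)[C@@H](O)CC[C@]1(C)C#C | intermediate
8 | (1R,3R)-3-bromo-1-ethynyl-1,2,2-trimethylcyclopentane | CC1(C)[C@H](Br)CC[C@]1(C)C#C | intermediate
9 | (R)-linalool, (3R)-3,7-dimethylocta-1,6-dien-3-ol | C=C[C@](C)(O)CCC=C(C)C | starting material
10 | triethyl{[(3R)-3,7-dimethylocta-1,6-dien-3-yl]oxy}silane | C=C[C@](C)(O[Si](CC)(CC)CC)CCC=C(C)C | intermediate
11 | methyl (4R)-4-methyl-4-[(triethylsilyl)oxy]hex-5-enoate | C=C[C@](C)(O[Si](CC)(CC)CC)CCC(=O)OC | intermediate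
12 | (4R)-N-methoxy-N,4-dimethyl-4-[(triethylsilyl)oxy]hex-5-enamide | C=C[C@](C)(O[Si](CC)(CC)CC)CCC(=O)N(C)OC | intermediate
13 | (4R)-N-methoxy-N,4-dimethyl-4-[(triethylsilyl)oxy]-4-(1,2,4-trioxolan-3-yl)butanamide, ozonide of 12 | C1(OCOO1)[C@](C)(O[Si](CC)(CC)CC)CCC(=O)N(C)OC | intermediate (not isolated)
14 | (4R)-N-methoxy-N,4-dimethyl-5-oxo-4-[(triethylsilyl)oxy]pentanamide | O=C[C@](C)(O[Si](CC)(CC)CC)CCC(=O)N(C)OC | intermediate
15 | dimethyl{(1E)-2-[(1R,3R)-3-bromo-1,2,2-trimethylcyclopentyl]prop-1-en-1-yl}alane | CC1(C)[C@H](Br)CC[C@]1(C)/C(C)=C/[Al](C)C | intermediate (not isolated)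
16 | lithium trimethyl{(1E)-2-[(1R,3R)-3-bromo-1,2,2-trimethylcyclopentyl]prop-1-en-1-yl}aluminate | [Li+].CC1(C)[C@H](Br)CC[C@]1(C)/C(C)=C/[Al-](C)(C)C | intermediate (not isolated)
17 | (4R,6E)-7-[(1R,3R)-3-bromo-1,2,2-trimethylcyclopentyl]-5-hydroxy-N-methoxy-N,4-dimethyl-4-[(triethylsilyl)oxy]oct-6-enamide, C5 epimers | CC1(C)[C@H](Br)CC[C@]1(C)/C(C)=C/C(O)[C@](C)(O[Si](CC)(CC)CC)CCC(=O)N(C)OC | intermediate
18 | (4R,6E)-7-[(1R,3R)-3-bromo-1,2,2-trimethylcyclopentyl]-N-methoxy-N,4-dimethyl-5-oxo-4-[(triethylsilyl)oxy]oct-6-enamide | CC1(C)[C@H](Br)CC[C@]1(C)/C(C)=C/C(=O)[C@](C)(O[Si](CC)(CC)CC)CCC(=O)N(C)OC | intermediate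
19 | (4R,5Z)-7-[(1R,3R)-3-bromo-1,2,2-trimethylcyclopentyl]-N-methoxy-N,4-dimethyl-4,5-bis[(triethylsilyl)oxy]octa-5,7-dienamide | CC1(C)[C@H](Br)CC[C@]1(C)C(=C)/C=C(\O[Si](CC)(CC)CC)[C@](C)(O[Si](CC)(CC)CC)CCC(=O)N(C)OC | intermediate
20 | bromomagnesium hemiaminal from 19 and the isopropenyl Grignard reagent (C1 bears OMgBr, N(Me)OMe and isopropenyl) | CC1(C)[C@H](Br)CC[C@]1(C)C(=C)/C=C(\O[Si](CC)(CC)CC)[C@](C)(O[Si](CC)(CC)CC)CCC(O[Mg]Br)(N(C)OC)C(C)=C | intermediate (not isolated)
21 | (6R,7Z)-9-[(1R,3R)-3-bromo-1,2,2-trimethylcyclopentyl]-2,6-dimethyl-6,7-bis[(triethylsilyl)oxy]deca-1,7,9-trien-3-one | CC1(C)[C@H](Br)CC[C@]1(C)C(=C)/C=C(\O[Si](CC)(CC)CC)[C@](C)(O[Si](CC)(CC)CC)CCC(=O)C(C)=C | intermediate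
22 | (4R,4aR,8aS)-6-[(1R,3R)-3-bromo-1,2,2-trimethylcyclopentyl]-4,8a-dimethyl-4,4a-bis[(triethylsilyl)oxy]-3,4,4a,7,8,8a-hexahydronaphthalen-1(2H)-one | CC1(C)[C@H](Br)CC[C@]1(C)C1=C[C@]2(O[Si](CC)(CC)CC)[C@](C)(O[Si](CC)(CC)CC)CCC(=O)[C@@]2(C)CC1 | intermediate
23 | potassium enolate of 22 (C1–O−, C1=C2) | CC1(C)[C@H](Br)CC[C@]1(C)C1=C[C@]2(O[Si](CC)(CC)CC)[C@](C)(O[Si](CC)(CC)CC)CC=C([O-])[C@@]2(C)CC1.[K+] | intermediate (not isolated)
24 | (4R,4aR,8aS)-6-[(1R,3R)-3-bromo-1,2,2-trimethylcyclopentyl]-4,8a-dimethyl-4,4a-bis[(triethylsilyl)oxy]-3,4,4a,7,8,8a-hexahydronaphthalen-1-yl trifluoromethanesulfonate | CC1(C)[C@H](Br)CC[C@]1(C)C1=C[C@]2(O[Si](CC)(CC)CC)[C@](C)(O[Si](CC)(CC)CC)CC=C(OS(=O)(=O)C(F)(F)F)[C@@]2(C)CC1 | intermediate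
25 | (4R,4aR,8aS)-1-bromo-6-[(1R,3R)-3-bromo-1,2,2-trimethylcyclopentyl]-4,8a-dimethyl-4,4a-bis[(triethylsilyl)oxy]-3,4,4a,7,8,8a-hexahydronaphthalene (plan locants) | CC1(C)[C@H](Br)CC[C@]1(C)C1=C[C@]2(O[Si](CC)(CC)CC)[C@](C)(O[Si](CC)(CC)CC)CC=C(Br)[C@@]2(C)CC1 | intermediate
26 | (1S,4R,4aR,8aS)-1-bromo-6-[(1R,3R)-3-bromo-1,2,2-trimethylcyclopentyl]-4,8a-dimethyl-4,4a-bis[(triethylsilyl)oxy]-1,2,3,4,4a,7,8,8a-octahydronaphthalene (plan locants) | CC1(C)[C@H](Br)CC[C@]1(C)C1=C[C@]2(O[Si](CC)(CC)CC)[C@](C)(O[Si](CC)(CC)CC)CC[C@H](Br)[C@@]2(C)CC1 | intermediate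
27 | (4aR,5R,8S,8aS)-8-bromo-3-[(1R,3R)-3-bromo-1,2,2-trimethylcyclopentyl]-5,8a-dimethyl-4a,5-bis[(triethylsilyl)oxy]-4a,5,6,7,8,8a-hexahydronaphthalen-2(1H)-one | CC1(C)[C@H](Br)CC[C@]1(C)C1=C[C@]2(O[Si](CC)(CC)CC)[C@](C)(O[Si](CC)(CC)CC)CC[C@H](Br)[C@@]2(C)CC1=O | intermediate
28 | (4aR,5R,8S,8aS)-8-bromo-3-[(1R,3R)-3-bromo-1,2,2-trimethylcyclopentyl]-4a,5-dihydroxy-5,8a-dimethyl-4a,5,6,7,8,8a-hexahydronaphthalen-2(1H)-one, CNP0216929.1 | CC1(C)[C@H](Br)CC[C@]1(C)C1=C[C@]2(O)[C@](C)(O)CC[C@H](Br)[C@@]2(C)CC1=O | target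

Total step count: 20. Longest linear sequence: 16 steps (steps 1–6 and 11–20, from 1); the linalool branch (steps 7–10) joins at step 11.

Steps most likely to fail

Step 15. The cycloaddition has to join two fully substituted carbons (C4a and C8a) beside the quaternary C4. It may therefore be so slow that hydrolysis of the dienol ether or intermolecular reaction takes over, or it may run with poor exo or facial selectivity. The fallback sets out from 21 and comes back at 22. It exchanges the silyl ether for a far stronger activating group, the free oxido substituent. Treating 21 with tetrabutylammonium difluorotriphenylsilicate in THF at –78 → –20 °C should cleave the dienol silyl ether selectively. The resulting dienolate should close rings A and B at low temperature by an oxyanion-accelerated cycloaddition (in the stepwise limit, vinylogous Michael addition followed by aldol closure). Protonation with aqueous NH4Cl should give (4R,4aR,8aS)-6-[(1R,3R)-3-bromo-1,2,2-trimethylcyclopentyl]-4a-hydroxy-4,8a-dimethyl-4-[(triethylsilyl)oxy]-3,4,4a,7,8,8a-hexahydronaphthalen-1(2H)-one F1. Silylation of the C4a hydroxyl with Et3SiOTf and 2,6-lutidine then returns to 22.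

Step 6. Ionisation of the activated carbinol with methyl migration from C2, or elimination toward C4, may outrun bromide attack at the hindered carbon. The fallback sets out from 3 and comes back at 8. It makes the C–Br bond first and adds hydrogen afterwards, so no substitution at the neopentyl carbon is needed.
- Esterification (MeI, K2CO3, DMF) should give methyl (1S)-1,2,2-trimethyl-3-oxocyclopentane-1-carboxylate F2.
- Enolisation toward the only α-CH2 and triflation (KN(SiMe3)2, PhNTf2) should give methyl (1S)-1,5,5-trimethyl-4-[(trifluoromethanesulfonyl)oxy]cyclopent-3-ene-1-carboxylate F3.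
- Nickel-catalysed halide exchange (Ni(cod)2, LiBr) should give methyl (1S)-4-bromo-1,5,5-trimethylcyclopent-3-ene-1-carboxylate F4.
- Diimide reduction (potassium azodicarboxylate, AcOH, MeOH), which is not directed by the ester, should give methyl (1S,3R)-3-bromo-1,2,2-trimethylcyclopentane-1-carboxylate F5. Facial control rests only on the small steric difference between CO2Me and CH3 on the remote quaternary carbon, so the C3 epimers would have to be separated here.
- Reduction with (i-Bu)2AlH should give [(1S,3R)-3-bromo-1,2,2-trimethylcyclopentyl]methanol F6.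
- Dess–Martin oxidation should give (1S,3R)-3-bromo-1,2,2-trimethylcyclopentane-1-carbaldehyde F7.
- Ohira–Bestmann homologation of F7 returns to 8.

Step 18. Hydrogen may be delivered to the wrong face because the silyloxy group on C4a crowds the desired one, turnover at the hindered bromoalkene may be slow, or bromine may be lost by hydrogenolysis. The fallback sets out from 25 and comes back at 26. It clears the desired face and uses an uncatalysed reagent that cannot reduce the hindered C5=C6 bond or cleave C–Br. HF·pyridine should remove both silyl groups to give the bromoalkene diol F8. Diimide (2-nitrobenzenesulfonylhydrazide, Et3N, CH2Cl2) should then add hydrogen from the face that now carries only the small C4a hydroxyl, anti to the C8a methyl, to give the saturated dibromo diol F9. Silylation of both hydroxyls (Et3SiOTf, 2,6-lutidine) returns to 26.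

Further compounds
F1 | step 15 | (4R,4aR,8aS)-6-[(1R,3R)-3-bromo-1,2,2-trimethylcyclopentyl]-4a-hydroxy-4,8a-dimethyl-4-[(triethylsilyl)oxy]-3,4,4a,7,8,8a-hexahydronaphthalen-1(2H)-one | CC1(C)[C@H](Br)CC[C@]1(C)C1=C[C@]2(O)[C@](C)(O[Si](CC)(CC)CC)CCC(=O)[C@@]2(C)CC1
F2 | step 6 | methyl (1S)-1,2,2-trimethyl-3-oxocyclopentane-1-carboxylate | CC1(C)C(=O)CC[C@]1(C)C(=O)OC
F3 | step 6 | methyl (1S)-1,5,5-trimethyl-4-[(trifluoromethanesulfonyl)oxy]cyclopent-3-ene-1-carboxylate | CC1(C)C(OS(=O)(=O)C(F)(F)F)=CC[C@]1(C)C(=O)OC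
F4 | step 6 | methyl (1S)-4-bromo-1,5,5-trimethylcyclopent-3-ene-1-carboxylate | CC1(C)C(Br)=CC[C@]1(C)C(=O)OC
F5 | step 6 | methyl (1S,3R)-3-bromo-1,2,2-trimethylcyclopentane-1-carboxylate | CC1(C)[C@H](Br)CC[C@]1(C)C(=O)OC
F6 | step 6 | [(1S,3R)-3-bromo-1,2,2-trimethylcyclopentyl]methanol | CC1(C)[C@H](Br)CC[C@]1(C)CO
F7 | step 6 | (1S,3R)-3-bromo-1,2,2-trimethylcyclopentane-1-carbaldehyde | CC1(C)[C@H](Br)CC[C@]1(C)C=O
F8 | step 18 | (4R,4aR,8aS)-1-bromo-6-[(1R,3R)-3-bromo-1,2,2-trimethylcyclopentyl]-4,8a-dimethyl-3,4,4a,7,8,8a-hexahydronaphthalene-4,4a-diol (plan locants) | CC1(C)[C@H](Br)CC[C@]1(C)C1=C[C@]2(O)[C@](C)(O)CC=C(Br)[C@@]2(C)CC1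
F9 | step 18 | (1S,4R,4aR,8aS)-1-bromo-6-[(1R,3R)-3-bromo-1,2,2-trimethylcyclopentyl]-4,8a-dimethyl-1,2,3,4,4a,7,8,8a-octahydronaphthalene-4,4a-diol (plan locants) | CC1(C)[C@H](Br)CC[C@]1(C)C1=C[C@]2(O)[C@](C)(O)CC[C@H](Br)[C@@]2(C)CC1
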